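## Retrosynthetic overview

1. No ring is constructed: the carbocycle is bought as a p-cresol, and the quinone is unveiled last by Teuber (Fremy's salt) oxidation of 4-hexaprenyl-2-methoxy-5-methylresorcinol at its only free ring C–H. Because the parent resorcinol is mirror-symmetric, the OH/OMe regiochemistry of the target follows automatically.
2. Key step: the ring–chain union is made at C1'–C2' (benzylic sp3–vinyl sp2), not at the aryl–allyl bond. A Ni(0)-catalysed coupling joins a benzylic chloride to an (E)-alkenylalane made by Zr-catalysed methylalumination of a C28 terminal alkyne, which creates the 2'E olefin in the same operation.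
3. C28 alkyne: geranylgeraniol → bromide → propargylation → methylalumination/CH2O (sets 6'E) → bromide → propargylation.
4. Benzylic chloride: 2,6-dibromo-4-methylphenol → O-methylation → double Pd hydroxylation → bis-MOM → directed ortho-metalation/CH2O → chloride.

Assumption: the target has no stereocentres (it is achiral), so "single enantiomer" is taken to mean the single all-E (2'E,6'E,10'E,14'E,18'E) geometric isomer.

## Route

**Step 1**
Reactants: 1, 2,6-dibromo-4-methylphenol
Product: 2, 1,3-dibromo-2-methoxy-5-methylbenzene
Conditions: MeI, K2CO3, acetone, reflux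
Reagents that add atoms: iodomethane, CI
Why: Williamson O-methylation of an acidic, non-enolisable phenol; this methyl becomes the target's methoxy group.

**Step 2**
Reactants: 2, 1,3-dibromo-2-methoxy-5-methylbenzene
Product: 3, 2-methoxy-5-methylbenzene-1,3-diol
Conditions: Pd2(dba)3 (2 mol %), t-BuXPhos (8 mol %), KOH (6 equiv), 1,4-dioxane/H2O 1:1, 100 °C, Ar; then 1 M HCl
Reagents that add atoms: potassium hydroxide, [K+].[OH-]
Why: Twofold Pd-catalysed C–O coupling of aryl bromides with hydroxide (Buchwald-type hydroxylation) gives a mirror-symmetric resorcinol whose two free ring positions are equivalent.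

**Step 3**
Reactants: 3, 2-methoxy-5-methylbenzene-1,3-diol
Product: 4, 2-methoxy-1,3-bis(methoxymethoxy)-5-methylbenzene
Conditions: MOMCl (2.5 equiv), i-Pr2NEt, CH2Cl2, 0 °C → rt
Reagents that add atoms: chloromethyl methyl ether, COCCl
Why: MOM acetal protection masks both phenols against organolithium, alane and Ni(0) and provides ortho-directing groups for the next step.

**Step 4**
Reactants: 4, 2-methoxy-1,3-bis(methoxymethoxy)-5-methylbenzene
Product: 5, [3-methoxy-2,4-bis(methoxymethoxy)-6-methylphenyl]methanol
Conditions: n-BuLi (1.1 equiv), TMEDA, THF, 0 °C, 1 h; (CH2O)n, −78 °C → rt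
Reagents that add atoms: paraformaldehyde (as formaldehyde), C=O
Why: MOM-directed ortho-metalation followed by hydroxymethylation; both ring C–H positions are equivalent, so mono-lithiation gives a single product and places the future C1' next to the methyl group.

**Step 5**
Reactants: 5, [3-methoxy-2,4-bis(methoxymethoxy)-6-methylphenyl]methanol
Product: 6, 1-(chloromethyl)-3-methoxy-2,4-bis(methoxymethoxy)-6-methylbenzene
Conditions: MsCl, LiCl, s-collidine, DMF, 0 °C; cold neutral work-up, used crude at once
Reagents that add atoms: lithium chloride, [Li+].[Cl-] (MsCl is only the activator)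
Why: Collington–Meyers chlorination (mesylate, then SN2 by chloride) is non-acidic, so the MOM acetals survive, and it uses no electrophilic chlorine that could attack the electron-rich ring.

**Step 6**
Reactants: 7, (2E,6E,10E)-geranylgeraniol
Product: 8, (2E,6E,10E)-geranylgeranyl bromide
Conditions: PBr3 (0.4 equiv), Et2O, −10 → 0 °C; used crude
Reagents that add atoms: phosphorus tribromide, BrP(Br)Br
Why: SN2-type bromination of a primary allylic alcohol at low temperature proceeds without allylic transposition or loss of 2E geometry.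

**Step 7**
Reactants: 8, geranylgeranyl bromide
Product: 9, (5E,9E,13E)-6,10,14,18-tetramethylnonadeca-5,9,13,17-tetraen-1-yne
Conditions: TMSC≡CCH3, n-BuLi, THF, −20 °C; add 8, −78 °C → rt; then MeOH, K2CO3, rt (one pot)
Reagents that add atoms: 1-(trimethylsilyl)propyne, CC#C[Si](C)(C)C (C3 unit retained; TMS lost)
Why: Propargylation by SN2 alkylation of 3-lithio-1-TMS-propyne at the primary allylic bromide (α-attack), then in situ methanolysis of the alkynyl–Si bond; the existing olefins are untouched.

**Step 8**
Reactants: 9, C23 tetraenyne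
Product: 10, (2E,6E,10E,14E)-geranylfarnesol (3,7,11,15,19-pentamethylicosa-2,6,10,14,18-pentaen-1-ol)
Conditions: Me3Al (2.5 equiv), Cp2ZrCl2 (0.25 equiv), ClCH2CH2Cl, rt, 16 h; evaporate, hexane; n-BuLi, −78 → 0 °C; (CH2O)n, THF, rt
Reagents that add atoms: trimethylaluminium, C[Al](C)C (CH3); paraformaldehyde, C=O (CH2OH)
Why: Negishi Zr-catalysed methylalumination is a regioselective syn addition (Me and Al cis), and the alkenylalanate is trapped by formaldehyde with retention, so the new trisubstituted olefin is E.

**Step 9**
Reactants: 10, geranylfarnesol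
Product: 11, (2E,6E,10E,14E)-geranylfarnesyl bromide
Conditions: PBr3 (0.4 equiv), Et2O, −10 → 0 °C; used crude
Reagents that add atoms: phosphorus tribromide, BrP(Br)Br
Why: Same primary allylic alcohol → bromide conversion as Step 6, with retention of geometry.

**Step 10**
Reactants: 11, geranylfarnesyl bromide
Product: 12, (5E,9E,13E,17E)-6,10,14,18,22-pentamethyltricosa-5,9,13,17,21-pentaen-1-yne
Conditions: TMSC≡CCH3, n-BuLi, THF, −20 °C; add 11, −78 °C → rt; then MeOH, K2CO3, rt (one pot)
Reagents that add atoms: 1-(trimethylsilyl)propyne, CC#C[Si](C)(C)C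
Why: Same SN2 propargylation/protodesilylation as Step 7, giving the terminal alkyne that carries prenyl units 2–6.

**Step 11 (key step)**
Reactants: 12, C28 pentaenyne (1.2 equiv); 6, benzylic chloride (1.0 equiv)
Product: 13, 1-[(2E,6E,10E,14E,18E)-3,7,11,15,19,23-hexamethyltetracosa-2,6,10,14,18,22-hexaen-1-yl]-3-methoxy-2,4-bis(methoxymethoxy)-6-methylbenzene
Conditions: 12, Me3Al (2 equiv), Cp2ZrCl2 (0.25 equiv), ClCH2CH2Cl, rt; strip volatiles (excess Me3Al), take up in THF; add to 6 and Ni(0) [NiCl2(PPh3)2 3 mol % / n-BuLi 6 mol %], THF, 0 °C → rt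
Reagents that add atoms: trimethylaluminium, C[Al](C)C (CH3 at C3')
Why: Syn methylalumination fixes the 2'E geometry, and the Ni(0)-catalysed benzylic chloride–alkenylalane cross-coupling (oxidative addition, Al→Ni transmetalation, reductive elimination) forms C1'–C2' with retention. There is no allyl electrophile, so SN2'/E–Z scrambling of the first prenyl unit cannot occur.

**Step 12**
Reactants: 13, bis-MOM hexaprenyl arene
Product: 14, 4-[(2E,6E,10E,14E,18E)-hexaprenyl]-2-methoxy-5-methylbenzene-1,3-diol
Conditions: TMSOTf (4 equiv), 2,2'-bipyridyl (6 equiv), CH2Cl2/MeCN, 0 °C → rt; then H2O; degassed solvents, product used at once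
Reagents that add atoms: none
Why: Bipyridyl-buffered silyl-triflate cleavage of aryl MOM acetals (via pyridinium and aryl TMS ether, then hydrolysis) is non-protic, which avoids acid-induced chroman formation or polyene cyclisation.

**Step 13**
Reactants: 14, hexaprenyl resorcinol
Product: 15, 3-demethylubiquinone-6 (3-hydroxy-2-methoxy-5-methyl-6-[(2E,6E,10E,14E,18E)-hexaprenyl]-1,4-benzoquinone)
Conditions: Fremy's salt (3 equiv), KH2PO4 buffer (pH ≈ 6), THF/H2O (or CH2Cl2/H2O with Aliquat 336), rt
Reagents that add atoms: potassium nitrosodisulfonate, [K+].[K+].[O]N(S(=O)(=O)[O-])S(=O)(=O)[O-] (supplies the new quinone oxygen)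
Why: Teuber oxidation of a phenol to a p-quinone: the single free ring position is para to the OH flanked by the prenyl chain, so that OH becomes the C=O next to the chain/OMe side. The other OH remains as the hydroxyl next to the new C=O and the methyl group, which is the target's pattern; the buffered radical oxidant leaves the olefins alone.

## Compound list

1 | 2,6-dibromo-4-methylphenol | Cc1cc(Br)c(O)c(Br)c1 | starting material
2 | 1,3-dibromo-2-methoxy-5-methylbenzene | COc1c(Br)cc(C)cc1Br | intermediate
3 | 2-methoxy-5-methylbenzene-1,3-diol | COc1c(O)cc(C)cc1O | intermediate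
4 | 2-methoxy-1,3-bis(methoxymethoxy)-5-methylbenzene | COCOc1cc(C)cc(OCOC)c1OC | intermediate
5 | [3-methoxy-2,4-bis(methoxymethoxy)-6-methylphenyl]methanol | OCc1c(C)cc(OCOC)c(OC)c1OCOC | intermediate
6 | 1-(chloromethyl)-3-methoxy-2,4-bis(methoxymethoxy)-6-methylbenzene | ClCc1c(C)cc(OCOC)c(OC)c1OCOC | intermediate
7 | (2E,6E,10E)-geranylgeraniol | OC/C=C(\C)CC/C=C(\C)CC/C=C(\C)CCC=C(C)C | starting material
8 | (2E,6E,10E)-geranylgeranyl bromide | BrC/C=C(\C)CC/C=C(\C)CC/C=C(\C)CCC=C(C)C | intermediate
9 | (5E,9E,13E)-6,10,14,18-tetramethylnonadeca-5,9,13,17-tetraen-1-yne | C#CCC/C=C(\C)CC/C=C(\C)CC/C=C(\C)CCC=C(C)C | intermediate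
10 | (2E,6E,10E,14E)-geranylfarnesol | OC/C=C(\C)CC/C=C(\C)CC/C=C(\C)CC/C=C(\C)CCC=C(C)C | intermediate
11 | (2E,6E,10E,14E)-geranylfarnesyl bromide | BrC/C=C(\C)CC/C=C(\C)CC/C=C(\C)CC/C=C(\C)CCC=C(C)C | intermediate
12 | (5E,9E,13E,17E)-6,10,14,18,22-pentamethyltricosa-5,9,13,17,21-pentaen-1-yne | C#CCC/C=C(\C)CC/C=C(\C)CC/C=C(\C)CC/C=C(\C)CCC=C(C)C | intermediate
13 | 1-[(all-E)-hexaprenyl]-3-methoxy-2,4-bis(methoxymethoxy)-6-methylbenzene | COCOc1cc(C)c(C/C=C(\C)CC/C=C(\C)CC/C=C(\C)CC/C=C(\C)CC/C=C(\C)CCC=C(C)C)c(OCOC)c1OC | intermediate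
14 | 4-[(all-E)-hexaprenyl]-2-methoxy-5-methylbenzene-1,3-diol | COc1c(O)cc(C)c(C/C=C(\C)CC/C=C(\C)CC/C=C(\C)CC/C=C(\C)CC/C=C(\C)CCC=C(C)C)c1O | intermediate
15 | 3-demethylubiquinone-6 | COC1=C(O)C(=O)C(C)=C(C/C=C(\C)CC/C=C(\C)CC/C=C(\C)CC/C=C(\C)CC/C=C(\C)CCC=C(C)C)C1=O | target

## Summary

Total step count: 13.
Longest linear sequence: 8 steps (either branch: Steps 1–5 or 6–10, then 11–13).

Three steps most likely to fail:

1. **Step 11 (Ni-catalysed benzyl chloride–alkenylalane coupling).** Risks are MOM cleavage or benzylic ionisation by the Me2AlCl formed, homocoupling, and about 5 % regioisomeric alane. Fallback: abandon the benzylic electrophile. Take the alkenylalanate from 12 on with (CH2O)n to hexaprenol, convert it to the bromide, and join it to the ring by the classical aryl–allyl union (ortho-lithiated 4 → aryl cuprate with CuBr·SMe2 + hexaprenyl bromide), then Steps 12–13.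

2. **Step 13 (Fremy oxidation of the very lipophilic, air-sensitive prenyl resorcinol).** Risks are poor phase contact, over-oxidation and chromenol formation. Fallback: move the C–H oxygenation to the start. Oxidise the small resorcinol 3 with Fremy's salt to 3-hydroxy-2-methoxy-5-methylbenzoquinone (fumigatin), reduce (Na2S2O4) and protect as the tris-MOM ether, then run DoM/CH2O, chlorination and the same Ni coupling. Global MOM removal then gives a hydroxy-hydroquinone that air or Ag2O converts to 15, so the end-game needs no C–H oxidation.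

3. **Step 5 (formation and handling of the doubly alkoxy-activated benzylic chloride).** Risks are self-alkylation and cyclisation of the ortho-MOM oxygen onto the benzylic carbon to a 1,3-benzodioxine. Fallback: avoid the halide. Convert 5 to its methyl carbonate, transmetalate the alkenylalane from 12 to the (E)-alkenyl pinacol boronate (MeOBpin), and join them by Pd/bisphosphine-catalysed benzylic carbonate Suzuki coupling.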